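**Retrosynthetic overview**
1. The target is cut at the bond between C5 of the benzofuran and the bridging CH2: a Michael addition of dihydrobenzofuran acylphloroglucinol 13 to the 3-methylidene-pyran-2,4-dione 21, made in the flask from pyranone 18 and dimethyl(methylidene)ammonium iodide 19 (Mannich, then loss of Me2NH).
2. Pyranone 18 comes from lactonisation of a 3,5-diketo ester, itself made by Claisen acylation of the dianion of methyl 3-oxopentanoate with a propanoyl Weinreb amide.
3. The isopropenyl group of 13 comes from dehydration of a 2-(2-hydroxypropan-2-yl)dihydrobenzofuran, formed by 5-exo phenoxide opening (inversion) of the (R)-epoxide from Shi epoxidation of a prenyl group.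
4. The prenylated acylphloroglucinol comes from phloroglucinol, (S)-2-methylbutanoyl chloride (chiral pool, Friedel–Crafts) and prenyl bromide.
5. Ring order: the benzene ring is bought; the dihydrofuran ring is closed on it (step 7); the pyranone ring is built separately (step 11); the two halves are joined last (step 12).

Assumption: (S)-2-methylbutanoic acid (≥98% ee) and the D-fructose-derived epoxidation ketone are bought; both stereocentres of the target read as (S) from the SMILES.

**Route**

Step 1
Reactants: 1 (2S)-2-methylbutanoic acid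
Product: 2 (2S)-2-methylbutanoyl chloride
Conditions: (COCl)2 (1.1 equiv), N,N-dimethylformamide (cat.), CH2Cl2, 0 °C to rt; concentrated, used crude
Reagents that add atoms: oxalyl chloride, ClC(=O)C(=O)Cl
Why: Acid chloride formation through the Vilsmeier-type chloroiminium species is base-free, so the (S) α-carbon taken from the chiral pool is not enolised.

Step 2
Reactants: 2 (2S)-2-methylbutanoyl chloride; 3 phloroglucinol
Product: 4 (2S)-2-methyl-1-(2,4,6-trihydroxyphenyl)butan-1-one
Conditions: AlCl3 (3.5 equiv), PhNO2/CH2Cl2, 0 °C to 40 °C; aq. HCl work-up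
Reagents that add atoms: none
Why: Friedel–Crafts C-acylation of the symmetrical, highly activated triol stops after one acylation because the chelated aryl ketone is deactivated, and the non-basic medium leaves the (S) α-carbon intact (ee checked by chiral HPLC).

Step 3
Reactants: 4 (2S)-2-methyl-1-(2,4,6-trihydroxyphenyl)butan-1-one; 5 prenyl bromide
Product: 6 (2S)-2-methyl-1-[2,4,6-trihydroxy-3-(3-methylbut-2-en-1-yl)phenyl]butan-1-one
Conditions: 5 (0.9 equiv), DBU (1.0 equiv), THF, 0 °C to rt
Reagents that add atoms: none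
Why: C-alkylation of the ambident phloroglucinolate by the soft allylic bromide puts one prenyl group on one of the two equivalent free ring carbons, a deficit of bromide limits double prenylation, and the phenolate form shields the ketone α-carbon from enolisation.

Step 4
Reactants: 6 (2S)-2-methyl-1-[2,4,6-trihydroxy-3-(3-methylbut-2-en-1-yl)phenyl]butan-1-one
Product: 7 (2S)-1-[2-hydroxy-4,6-bis(methoxymethoxy)-3-(3-methylbut-2-en-1-yl)phenyl]-2-methylbutan-1-one
Conditions: MOMCl (2.3 equiv), i-Pr2NEt (3 equiv), CH2Cl2, 0 °C to rt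
Reagents that add atoms: chloromethyl methyl ether (MOMCl), COCCl
Why: Williamson-type etherification caps the acidic para hydroxyl and the unhindered ortho hydroxyl, while the ortho hydroxyl flanked by the prenyl group stays free because it is shielded and held in the hydrogen bond to the ketone (regiochemistry confirmed by HMBC).

Step 5
Reactants: 7 (2S)-1-[2-hydroxy-4,6-bis(methoxymethoxy)-3-(3-methylbut-2-en-1-yl)phenyl]-2-methylbutan-1-one
Product: 8 3,5-bis(methoxymethoxy)-2-[(2S)-2-methylbutanoyl]-6-(3-methylbut-2-en-1-yl)phenyl acetate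
Conditions: Ac2O (1.5 equiv), Et3N (2 equiv), 4-(dimethylamino)pyridine (cat.), CH2Cl2, rt
Reagents that add atoms: acetic anhydride, CC(=O)OC(C)=O
Why: Nucleophile-catalysed O-acylation masks the last phenol so that the electron-rich ring is not oxidised in the epoxidation and the phenol can be released later by mild methanolysis.

Step 6
Reactants: 8 3,5-bis(methoxymethoxy)-2-[(2S)-2-methylbutanoyl]-6-(3-methylbut-2-en-1-yl)phenyl acetate
Product: 9 2-{[(2R)-3,3-dimethyloxiran-2-yl]methyl}-3,5-bis(methoxymethoxy)-6-[(2S)-2-methylbutanoyl]phenyl acetate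
Conditions: 1,2:4,5-di-O-isopropylidene-β-D-erythro-2,3-hexodiulo-2,6-pyranose (0.3 equiv), Oxone (2KHSO5·KHSO4·K2SO4), K2CO3, Bu4NHSO4 (cat.), MeCN/dimethoxymethane, aq. Na2B4O7/Na2EDTA buffer, 0 °C
Reagents that add atoms: potassium peroxymonosulfate (KHSO5, the active oxidant of Oxone), [K+].[O-]S(=O)(=O)OO
Why: Shi asymmetric epoxidation of the trisubstituted prenyl olefin by the chiral dioxirane of the D-fructose-derived ketone goes through the spiro transition state to the (R)-epoxide (typically above 90% ee), and any acetate lost at this pH only leads on to the cyclised product of step 7.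

Step 7
Reactants: 9 2-{[(2R)-3,3-dimethyloxiran-2-yl]methyl}-3,5-bis(methoxymethoxy)-6-[(2S)-2-methylbutanoyl]phenyl acetate
Product: 11 (2S)-1-[(2S)-2-(2-hydroxypropan-2-yl)-4,6-bis(methoxymethoxy)-2,3-dihydro-1-benzofuran-7-yl]-2-methylbutan-1-one, via epoxy phenol 10 (not isolated)
Conditions: K2CO3 (0.5 equiv), MeOH, 0 °C to rt, 2 h
Reagents that add atoms: none
Why: Methanolysis of the aryl acetate frees the phenoxide, which opens the epoxide by a 5-exo-tet SN2 attack at the less substituted carbon with inversion, so the (R)-epoxide carbon becomes the (S)-configured C2 of the dihydrobenzofuran, and the minor diastereomer from imperfect epoxidation is removed here by chromatography.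

Step 8
Reactants: 11 (2S)-1-[(2S)-2-(2-hydroxypropan-2-yl)-4,6-bis(methoxymethoxy)-2,3-dihydro-1-benzofuran-7-yl]-2-methylbutan-1-one
Product: 12 (2S)-1-[(2S)-4,6-bis(methoxymethoxy)-2-(prop-1-en-2-yl)-2,3-dihydro-1-benzofuran-7-yl]-2-methylbutan-1-one
Conditions: Burgess reagent (1.8 equiv), toluene, 60 °C
Reagents that add atoms: none
Why: Burgess dehydration is a neutral syn-elimination through the sulfamate ester that preferentially removes one of the six methyl hydrogens, giving the isopropenyl group without touching the C2–O stereocentre, the MOM ethers or the ketone.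

Step 9
Reactants: 12 (2S)-1-[(2S)-4,6-bis(methoxymethoxy)-2-(prop-1-en-2-yl)-2,3-dihydro-1-benzofuran-7-yl]-2-methylbutan-1-one
Product: 13 (2S)-1-[(2S)-4,6-dihydroxy-2-(prop-1-en-2-yl)-2,3-dihydro-1-benzofuran-7-yl]-2-methylbutan-1-one
Conditions: conc. HCl (cat.), MeOH, 40 °C
Reagents that add atoms: none
Why: Acid-catalysed acetal exchange with methanol cleaves both aryl MOM ethers under conditions mild enough for the 1,1-disubstituted alkene, the allylic aryl ether and both stereocentres.

Step 10
Reactants: 14 methyl 3-oxopentanoate; 15 N-methoxy-N-methylpropanamide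
Product: 17 methyl 4-methyl-3,5-dioxoheptanoate, via dienolate dianion 16 (not isolated)
Conditions: NaH (1.1 equiv), THF, 0 °C; n-BuLi (1.05 equiv), 0 °C; 15 (0.9 equiv), −78 °C to 0 °C; aq. HCl work-up
Reagents that add atoms: none
Why: Claisen-type acylation of the β-keto ester dianion takes place at the more reactive γ-carbanion and the Weinreb amide stops at the chelated tetrahedral intermediate, so one acyl transfer gives the 3,5-diketo ester, whose new C4 centre is racemic, enolisable and lost in the next step.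

Step 11
Reactants: 17 methyl 4-methyl-3,5-dioxoheptanoate
Product: 18 6-ethyl-4-hydroxy-5-methyl-2H-pyran-2-one
Conditions: DBU (1.5 equiv), toluene, reflux; aq. HCl work-up
Reagents that add atoms: none
Why: Base-mediated lactonisation (attack of the C5 enolate oxygen on the methyl ester) closes the 4-hydroxy-2-pyranone with loss of methanol.

Step 12
Reactants: 18 6-ethyl-4-hydroxy-5-methyl-2H-pyran-2-one; 19 dimethyl(methylidene)ammonium iodide (Eschenmoser's salt); 13 (2S)-1-[(2S)-4,6-dihydroxy-2-(prop-1-en-2-yl)-2,3-dihydro-1-benzofuran-7-yl]-2-methylbutan-1-one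
Product: 22 6-ethyl-3-{[(2S)-4,6-dihydroxy-7-[(2S)-2-methylbutanoyl]-2-(prop-1-en-2-yl)-2,3-dihydro-1-benzofuran-5-yl]methyl}-4-hydroxy-5-methyl-2H-pyran-2-one, via Mannich base 20 (not isolated), via methylidene pyrandione 21 (not isolated)
Conditions: 18 (1.2 equiv), 19 (1.2 equiv), MeCN, rt, 1 h; then 13 (1.0 equiv), 60 °C
Reagents that add atoms: none
Why: Mannich aminomethylation of the pyranone at C3 and thermal loss of dimethylamine give the 3-methylidene-pyran-2,4-dione, a strong Michael acceptor that is attacked intermolecularly by the only free nucleophilic ring carbon (C5) of 13, and rearomatisation gives the methylene-bridged target with no stereocentre touched (the iminium salt is consumed before 13 and its alkene are added).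

**Compound list**
1 | (2S)-2-methylbutanoic acid | CC[C@H](C)C(=O)O | starting material
2 | (2S)-2-methylbutanoyl chloride | CC[C@H](C)C(Cl)=O | intermediate
3 | phloroglucinol (benzene-1,3,5-triol) | Oc1cc(O)cc(O)c1 | starting material
4 | (2S)-2-methyl-1-(2,4,6-trihydroxyphenyl)butan-1-one | CC[C@H](C)C(=O)c1c(O)cc(O)cc1O | intermediate
5 | prenyl bromide (1-bromo-3-methylbut-2-ene) | CC(C)=CCBr | starting material
6 | (2S)-2-methyl-1-[2,4,6-trihydroxy-3-(3-methylbut-2-en-1-yl)phenyl]butan-1-one | CC[C@H](C)C(=O)c1c(O)cc(O)c(CC=C(C)C)c1O | intermediate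
7 | (2S)-1-[2-hydroxy-4,6-bis(methoxymethoxy)-3-(3-methylbut-2-en-1-yl)phenyl]-2-methylbutan-1-one | CC[C@H](C)C(=O)c1c(OCOC)cc(OCOC)c(CC=C(C)C)c1O | intermediate
8 | 3,5-bis(methoxymethoxy)-2-[(2S)-2-methylbutanoyl]-6-(3-methylbut-2-en-1-yl)phenyl acetate | CC[C@H](C)C(=O)c1c(OCOC)cc(OCOC)c(CC=C(C)C)c1OC(C)=O | intermediate
9 | 2-{[(2R)-3,3-dimethyloxiran-2-yl]methyl}-3,5-bis(methoxymethoxy)-6-[(2S)-2-methylbutanoyl]phenyl acetate | CC[C@H](C)C(=O)c1c(OCOC)cc(OCOC)c(C[C@H]2OC2(C)C)c1OC(C)=O | intermediate
10 | (2S)-1-[3-{[(2R)-3,3-dimethyloxiran-2-yl]methyl}-2-hydroxy-4,6-bis(methoxymethoxy)phenyl]-2-methylbutan-1-one (epoxy phenol, not isolated) | CC[C@H](C)C(=O)c1c(OCOC)cc(OCOC)c(C[C@H]2OC2(C)C)c1O | intermediate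
11 | (2S)-1-[(2S)-2-(2-hydroxypropan-2-yl)-4,6-bis(methoxymethoxy)-2,3-dihydro-1-benzofuran-7-yl]-2-methylbutan-1-one | CC(C)(O)[C@@H]1Cc2c(OCOC)cc(OCOC)c(C(=O)[C@@H](C)CC)c2O1 | intermediate
12 | (2S)-1-[(2S)-4,6-bis(methoxymethoxy)-2-(prop-1-en-2-yl)-2,3-dihydro-1-benzofuran-7-yl]-2-methylbutan-1-one | C=C(C)[C@@H]1Cc2c(OCOC)cc(OCOC)c(C(=O)[C@@H](C)CC)c2O1 | intermediate
13 | (2S)-1-[(2S)-4,6-dihydroxy-2-(prop-1-en-2-yl)-2,3-dihydro-1-benzofuran-7-yl]-2-methylbutan-1-one | C=C(C)[C@@H]1Cc2c(O)cc(O)c(C(=O)[C@@H](C)CC)c2O1 | intermediate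
14 | methyl 3-oxopentanoate | CCC(=O)CC(=O)OC | starting material
15 | N-methoxy-N-methylpropanamide | CCC(=O)N(C)OC | starting material
16 | sodium lithium dienolate (dianion) of methyl 3-oxopentanoate (not isolated) | C[CH-]C(=O)[CH-]C(=O)OC.[Na+].[Li+] | intermediate
17 | methyl 4-methyl-3,5-dioxoheptanoate (racemic at C4, enolised) | CCC(=O)C(C)C(=O)CC(=O)OC | intermediate
18 | 6-ethyl-4-hydroxy-5-methyl-2H-pyran-2-one | CCc1oc(=O)cc(O)c1C | intermediate
19 | dimethyl(methylidene)ammonium iodide (Eschenmoser's salt) | C=[N+](C)C.[I-] | starting material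
20 | 3-[(dimethylamino)methyl]-6-ethyl-4-hydroxy-5-methyl-2H-pyran-2-one (Mannich base, not isolated) | CCc1oc(=O)c(CN(C)C)c(O)c1C | intermediate
21 | 6-ethyl-5-methyl-3-methylidene-2H-pyran-2,4(3H)-dione (not isolated) | CCC1=C(C)C(=O)C(=C)C(=O)O1 | intermediate
22 | 6-ethyl-3-{[(2S)-4,6-dihydroxy-7-[(2S)-2-methylbutanoyl]-2-(prop-1-en-2-yl)-2,3-dihydro-1-benzofuran-5-yl]methyl}-4-hydroxy-5-methyl-2H-pyran-2-one | C=C(C)[C@@H]1Cc2c(O)c(Cc3c(O)c(C)c(CC)oc3=O)c(O)c(C(=O)[C@@H](C)CC)c2O1 | target

**Totals**
Total step count: 12. Longest linear sequence: 10 steps (steps 1 to 9, then step 12); the pyranone branch is 2 steps (10 and 11).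

**Three steps most likely to fail**

Step 3 (direct mono-C-prenylation: O-alkylation and double prenylation lower the yield, and step 4 then depends on which ortho hydroxyl stays free). The fallback sets out from 4 and comes back at 7, bypassing 6. Compound 4 is first treated with MOMCl and i-Pr2NEt to give (2S)-1-[2-hydroxy-4,6-bis(methoxymethoxy)phenyl]-2-methylbutan-1-one F1, which has no regiochemical ambiguity because 4 is symmetrical. The remaining chelated phenol is O-alkylated with 3-chloro-3-methylbut-1-yne (DBU, CuCl2 cat., MeCN, 0 °C) to give (2S)-1-{2,4-bis(methoxymethoxy)-6-[(2-methylbut-3-yn-2-yl)oxy]phenyl}-2-methylbutan-1-one F2. Semihydrogenation (H2, Pd/CaCO3 poisoned by Pb(OAc)2, quinoline, EtOAc) gives (2S)-1-{2,4-bis(methoxymethoxy)-6-[(2-methylbut-3-en-2-yl)oxy]phenyl}-2-methylbutan-1-one F3. Heating F3 (N,N-diethylaniline, 130 °C) triggers an aromatic Claisen rearrangement to the only hydrogen-bearing ortho carbon, which gives 7 with the prenyl group necessarily next to the free phenol.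

Step 8 (dehydration could give some of the isopropylidene enol ether or the aromatised benzofuran instead of the isopropenyl group). The fallback sets out from 7 and comes back at 12, forming the ring and the isopropenyl group in one event. Allylic oxidation of 7 (SeO2 cat., t-BuOOH, CH2Cl2) gives (2S)-1-{2-hydroxy-3-[(2E)-4-hydroxy-3-methylbut-2-en-1-yl]-4,6-bis(methoxymethoxy)phenyl}-2-methylbutan-1-one F4. Selective acylation of the primary allylic alcohol (methyl chloroformate, pyridine, CH2Cl2, −20 °C) gives (2E)-4-{2-hydroxy-4,6-bis(methoxymethoxy)-3-[(2S)-2-methylbutanoyl]phenyl}-2-methylbut-2-en-1-yl methyl carbonate F5. Asymmetric intramolecular allylic etherification of F5 with Pd2(dba)3·CHCl3 (a zerovalent palladium source) and the chiral N,N'-(cyclohexane-1,2-diyl)bis[2-(diphenylphosphanyl)benzamide] ligand in CH2Cl2 closes the 5-membered ring at the internal allyl terminus and gives 12. The ligand enantiomer that gives (2S) is fixed by chiral HPLC comparison with 12 from the main route.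

Step 12 (the methylidene pyrandione can be trapped by a second pyranone to give the bis-pyranone, or the Mannich base may not eliminate cleanly). The fallback sets out from 13 and comes back at 22 with the roles reversed. Aminomethylation of 13 at C5 with bis(dimethylamino)methane (dioxane, rt) gives (2S)-1-[(2S)-5-[(dimethylamino)methyl]-4,6-dihydroxy-2-(prop-1-en-2-yl)-2,3-dihydro-1-benzofuran-7-yl]-2-methylbutan-1-one F6. Heating F6 with pyranone 18 (dioxane, 90 °C) expels dimethylamine to an ortho-quinone methide on the phloroglucinol half, which the pyranone C3 traps by Michael addition to give 22.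

**Further compounds**
F1 | step 3 | (2S)-1-[2-hydroxy-4,6-bis(methoxymethoxy)phenyl]-2-methylbutan-1-one | CC[C@H](C)C(=O)c1c(OCOC)cc(OCOC)cc1O
F2 | step 3 | (2S)-1-{2,4-bis(methoxymethoxy)-6-[(2-methylbut-3-yn-2-yl)oxy]phenyl}-2-methylbutan-1-one | CC[C@H](C)C(=O)c1c(OCOC)cc(OCOC)cc1OC(C)(C)C#C
F3 | step 3 | (2S)-1-{2,4-bis(methoxymethoxy)-6-[(2-methylbut-3-en-2-yl)oxy]phenyl}-2-methylbutan-1-one | CC[C@H](C)C(=O)c1c(OCOC)cc(OCOC)cc1OC(C)(C)C=C
F4 | step 8 | (2S)-1-{2-hydroxy-3-[(2E)-4-hydroxy-3-methylbut-2-en-1-yl]-4,6-bis(methoxymethoxy)phenyl}-2-methylbutan-1-one | CC[C@H](C)C(=O)c1c(OCOC)cc(OCOC)c(C/C=C(\C)CO)c1O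
F5 | step 8 | (2E)-4-{2-hydroxy-4,6-bis(methoxymethoxy)-3-[(2S)-2-methylbutanoyl]phenyl}-2-methylbut-2-en-1-yl methyl carbonate | CC[C@H](C)C(=O)c1c(OCOC)cc(OCOC)c(C/C=C(\C)COC(=O)OC)c1O
F6 | step 12 | (2S)-1-[(2S)-5-[(dimethylamino)methyl]-4,6-dihydroxy-2-(prop-1-en-2-yl)-2,3-dihydro-1-benzofuran-7-yl]-2-methylbutan-1-one | C=C(C)[C@@H]1Cc2c(O)c(CN(C)C)c(O)c(C(=O)[C@@H](C)CC)c2O1
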